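**Retrosynthetic overview**
1. Numbering: ring A = 3,4-dimethoxyphenyl, C7 = carbinol carbon, C8 = aryloxy-bearing carbon, C9 = CH2OH, ring B = primed atoms (O4' = ether oxygen, O3' = free phenol oxygen). In the end game, the β-hydroxy ketone on C1' is carried as a 3-aryl-4,5-dihydroisoxazole, one temporary ring that masks both C=O and CH2OH, and C9 is carried as a methyl ester.
2. Key disconnection C7–C8: C7 is raised to the acyl level and parked as the 3,4-dimethoxybenzoate of O3', and C8 is the CH2 of an aryloxyacetate on O4'. A base-induced O-to-C aroyl shift, followed in the same flask by transfer hydrogenation under dynamic kinetic resolution, should turn this achiral ester into the threo (7S,8R) hydroxy ester with the phenol already free.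
3. Enabling feature: in ring B the free phenolic oxygen O3' sits ortho to the ether oxygen O4' that carries C8. An aroyl group on O3' and a C8 enolate therefore meet over six atoms (C8–O4'–C4'–C3'–O3'–C7), and the C8–H then flanked by the C7 ketone and the C9 ester is acidic enough to make C8 stereolabile.
4. The achiral precursor comes in four steps from 3,4-dihydroxy-5-methoxybenzaldehyde, methyl bromoacetate, 3,4-dimethoxybenzoyl chloride, hydroxylamine and ethylene. The aroyl group serves as the only phenol protection and then becomes ring A/C7.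
5. Ring order: both benzene rings are bought; the dihydroisoxazole is closed in step 4; a transient 1,4-benzodioxane adduct is closed and opened within step 5; the dihydroisoxazole is opened in step 7.

Key step: step 5

Remark: the given SMILES is read as the threo (7S,8S) isomer; the geometry of the aldoxime intermediate (drawn E) has no consequence because it is lost on the way to the nitrile oxide.

Step 1
Reactants: 1 3,4-dihydroxy-5-methoxybenzaldehyde; 2 methyl bromoacetate
Product: 3 methyl 2-(4-formyl-2-hydroxy-6-methoxyphenoxy)acetate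
Conditions: Li2CO3 (1.1 equiv), 2 (1.0 equiv), DMF, 45 °C
Reagents that add atoms: methyl bromoacetate (2), COC(=O)CBr
Why: Williamson ether synthesis in which the 4-OH, para to the formyl group, is clearly the more acidic phenol, so that one equivalent of a weak base should ionise and alkylate only this oxygen.

Step 2
Reactants: 3 methyl 2-(4-formyl-2-hydroxy-6-methoxyphenoxy)acetate; 4 3,4-dimethoxybenzoyl chloride
Product: 5 5-formyl-3-methoxy-2-(2-methoxy-2-oxoethoxy)phenyl 3,4-dimethoxybenzoate
Conditions: Et3N, DMAP (cat.), CH2Cl2, 0 °C → rt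
Reagents that add atoms: 3,4-dimethoxybenzoyl chloride (4), COc1ccc(C(=O)Cl)cc1OC
Why: DMAP-catalysed O-acylation of the only free phenol, which protects O3' and at the same time places ring A and the future C7 next to the aryloxyacetate arm.

Step 3
Reactants: 5 5-formyl-3-methoxy-2-(2-methoxy-2-oxoethoxy)phenyl 3,4-dimethoxybenzoate
Product: 6 5-[(E)-(hydroxyimino)methyl]-3-methoxy-2-(2-methoxy-2-oxoethoxy)phenyl 3,4-dimethoxybenzoate
Conditions: NH2OH·HCl (1.05 equiv), NaOAc, THF/H2O, 0 °C → rt
Reagents that add atoms: hydroxylamine hydrochloride, NO.Cl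
Why: Oxime condensation, in which the aldehyde should react in the acetate buffer far faster than the electron-rich aryl benzoate or the methyl ester is attacked by the small excess of hydroxylamine.

Step 4
Reactants: 6 5-[(E)-(hydroxyimino)methyl]-3-methoxy-2-(2-methoxy-2-oxoethoxy)phenyl 3,4-dimethoxybenzoate; 7 ethylene
Product: 10 5-(4,5-dihydroisoxazol-3-yl)-3-methoxy-2-(2-methoxy-2-oxoethoxy)phenyl 3,4-dimethoxybenzoate, via hydroximoyl chloride 8 (not isolated), via nitrile oxide 9 (not isolated)
Conditions: NCS (1.05 equiv), DMF, rt; then ethylene (5 bar), Et3N (slow addition), CH2Cl2, 0 °C → rt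
Reagents that add atoms: ethylene (7), C=C; N-chlorosuccinimide, O=C1CCC(=O)N1Cl (its chlorine stays only in 8)
Why: Chlorination and dehydrochlorination of the aldoxime release the nitrile oxide at low stationary concentration, and its concerted Huisgen 1,3-dipolar cycloaddition to the symmetrical dipolarophile closes the five-membered ring without any regio- or stereochemical question, while the aroyl group shields the phenol from the chlorinating agent.

Step 5
Reactants: 10 5-(4,5-dihydroisoxazol-3-yl)-3-methoxy-2-(2-methoxy-2-oxoethoxy)phenyl 3,4-dimethoxybenzoate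
Product: 12 methyl (2R,3S)-2-[4-(4,5-dihydroisoxazol-3-yl)-2-hydroxy-6-methoxyphenoxy]-3-(3,4-dimethoxyphenyl)-3-hydroxypropanoate, via racemic β-keto ester 11 (not isolated)
Conditions: LiHMDS (2.2 equiv), THF, −78 → 0 °C; then HCO2H/Et3N (5:2), RuCl[(R,R)-TsDPEN](p-cymene) (2 mol %), 35 °C
Reagents that add atoms: none
Why: Proposed new method: LiHMDS turns the O–CH2–CO2Me group (C8) into its ester enolate, which attacks the carbonyl carbon C7 of the neighbouring aryl ester, and the tetrahedral adduct expels the O3' phenoxide, so that one event makes the C7–C8 bond, cuts the tether and frees the phenol of the target, driven by the stabilised enolate of β-keto ester 11. The closest known reaction types are the Baker–Venkataraman O-to-C aroyl shift and the Chan rearrangement of acyloxyacetates for this stage and the Noyori–Ikariya transfer hydrogenation of α-alkoxy β-keto esters under dynamic kinetic resolution for the second stage, and what is new is the catechol-bridged ester enolate and the running of both stages in one flask. The only ring closed is the transient 2-oxido-1,4-benzodioxane (C8–O4'–C4'–C3'–O3'–C7), formed in a favoured 6-(enolexo)-exo-trig mode and opened again at once. After acidification 11 is a fast-exchanging mixture of both C8 enantiomers, the enol and the cyclic hemiketals, and the (R,R)-TsDPEN ruthenium hydride reduces only the open keto form, adding hydride to the carbonyl face fixed by the CH/π contact between its η6-arene and ring A, which sets C7 as S (the sense that gives (R)-1-phenylethanol from acetophenone, with the descriptor changed because C8 outranks aryl). C8 is set by matching, since hydride attack anti to the C8–OAr bond (polar Felkin–Anh) makes the (2R)-enantiomer of 11 the fast one and gives the syn (threo) product, while Et3N racemises the acidic C8–H faster than the slow enantiomer is reduced. The step needs C- over O-acylation (six- against eight-membered transition state), deprotonation at C8 and not at C4 of the dihydroisoxazole (LiHMDS is too weak a base for the latter) and a C=N–O unit inert to the ruthenium hydride (oxime ethers are not reduced under these conditions).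

Step 6
Reactants: 12 methyl (2R,3S)-2-[4-(4,5-dihydroisoxazol-3-yl)-2-hydroxy-6-methoxyphenoxy]-3-(3,4-dimethoxyphenyl)-3-hydroxypropanoate
Product: 13 (1S,2S)-2-[4-(4,5-dihydroisoxazol-3-yl)-2-hydroxy-6-methoxyphenoxy]-1-(3,4-dimethoxyphenyl)propane-1,3-diol
Conditions: LiBH4 (4 equiv), THF, 0 °C → rt; aq NH4Cl
Reagents that add atoms: none
Why: Chemoselective borohydride reduction of the activated α-aryloxy-β-hydroxy ester to the primary alcohol, in which the cyclic oxime ether is inert and neither stereocentre is touched (the descriptor at C8 changes from R to S only because the priority of C9 drops).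

Step 7
Reactants: 13 (1S,2S)-2-[4-(4,5-dihydroisoxazol-3-yl)-2-hydroxy-6-methoxyphenoxy]-1-(3,4-dimethoxyphenyl)propane-1,3-diol
Product: 14 1-(4-{[(1S,2S)-1-(3,4-dimethoxyphenyl)-1,3-dihydroxypropan-2-yl]oxy}-3-hydroxy-5-methoxyphenyl)-3-hydroxypropan-1-one
Conditions: H2 (1 atm), Raney Ni, B(OH)3, MeOH/H2O (5:1), rt
Reagents that add atoms: water, O
Why: Hydrogenolytic N–O cleavage of the 2-isoxazoline and hydrolysis of the resulting β-hydroxy imine in a boric acid buffer (the isoxazoline route to β-hydroxy ketones), which should be mild enough to leave the benzylic C7–OH, the aryl ether and the new ketone intact.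

**Compound list**
1 | 3,4-dihydroxy-5-methoxybenzaldehyde | COc1cc(C=O)cc(O)c1O | starting material
2 | methyl bromoacetate | COC(=O)CBr | starting material
3 | methyl 2-(4-formyl-2-hydroxy-6-methoxyphenoxy)acetate | COC(=O)COc1c(O)cc(C=O)cc1OC | intermediate
4 | 3,4-dimethoxybenzoyl chloride | COc1ccc(C(=O)Cl)cc1OC | starting material
5 | 5-formyl-3-methoxy-2-(2-methoxy-2-oxoethoxy)phenyl 3,4-dimethoxybenzoate | COC(=O)COc1c(OC(=O)c2ccc(OC)c(OC)c2)cc(C=O)cc1OC | intermediate
6 | 5-[(E)-(hydroxyimino)methyl]-3-methoxy-2-(2-methoxy-2-oxoethoxy)phenyl 3,4-dimethoxybenzoate | COC(=O)COc1c(OC(=O)c2ccc(OC)c(OC)c2)cc(/C=N/O)cc1OC | intermediate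
7 | ethylene | C=C | starting material
8 | 5-[(Z)-chloro(hydroxyimino)methyl]-3-methoxy-2-(2-methoxy-2-oxoethoxy)phenyl 3,4-dimethoxybenzoate (hydroximoyl chloride, not isolated) | COC(=O)COc1c(OC(=O)c2ccc(OC)c(OC)c2)cc(/C(Cl)=N/O)cc1OC | intermediate
9 | 3-(3,4-dimethoxybenzoyloxy)-5-methoxy-4-(2-methoxy-2-oxoethoxy)benzonitrile oxide (not isolated) | COC(=O)COc1c(OC(=O)c2ccc(OC)c(OC)c2)cc(C#[N+][O-])cc1OC | intermediate
10 | 5-(4,5-dihydroisoxazol-3-yl)-3-methoxy-2-(2-methoxy-2-oxoethoxy)phenyl 3,4-dimethoxybenzoate | COC(=O)COc1c(OC(=O)c2ccc(OC)c(OC)c2)cc(C3=NOCC3)cc1OC | intermediate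
11 | methyl 2-[4-(4,5-dihydroisoxazol-3-yl)-2-hydroxy-6-methoxyphenoxy]-3-(3,4-dimethoxyphenyl)-3-oxopropanoate (racemic, stereolabile at C8, not isolated) | COC(=O)C(Oc1c(O)cc(C2=NOCC2)cc1OC)C(=O)c1ccc(OC)c(OC)c1 | intermediate
12 | methyl (2R,3S)-2-[4-(4,5-dihydroisoxazol-3-yl)-2-hydroxy-6-methoxyphenoxy]-3-(3,4-dimethoxyphenyl)-3-hydroxypropanoate | COc1ccc([C@H](O)[C@H](C(=O)OC)Oc2c(O)cc(C3=NOCC3)cc2OC)cc1OC | intermediate
13 | (1S,2S)-2-[4-(4,5-dihydroisoxazol-3-yl)-2-hydroxy-6-methoxyphenoxy]-1-(3,4-dimethoxyphenyl)propane-1,3-diol | COc1ccc([C@H](O)[C@H](CO)Oc2c(O)cc(C3=NOCC3)cc2OC)cc1OC | intermediate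
14 | 1-(4-{[(1S,2S)-1-(3,4-dimethoxyphenyl)-1,3-dihydroxypropan-2-yl]oxy}-3-hydroxy-5-methoxyphenyl)-3-hydroxypropan-1-one | COc1ccc([C@H](O)[C@H](CO)Oc2c(O)cc(C(=O)CCO)cc2OC)cc1OC | target

Total step count: 7. Longest linear sequence: 7 steps (1 → 14).

**Steps most likely to fail**

Step 5 (bears the label).
- What may go wrong: the aroyl transfer may stay incomplete through proton exchange between the enolate and the released acidic sites, or through intermolecular Claisen condensation. The lithium and silazane residues carried into the second stage may slow the ruthenium hydride cycle. The bulky ortho,ortho'-disubstituted aryloxy group may erode the syn preference of the reduction.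
- The fallback uses known chemistry, an auxiliary-controlled boron aldol with C7 at the aldehyde level. It sets out from 10 and comes back at 14.
- K2CO3 in MeOH removes the aroyl group and gives methyl 2-[4-(4,5-dihydroisoxazol-3-yl)-2-hydroxy-6-methoxyphenoxy]acetate F1.
- BnBr/K2CO3 in DMF gives methyl 2-[2-(benzyloxy)-4-(4,5-dihydroisoxazol-3-yl)-6-methoxyphenoxy]acetate F2.
- LiOH in THF/H2O gives 2-[2-(benzyloxy)-4-(4,5-dihydroisoxazol-3-yl)-6-methoxyphenoxy]acetic acid F3.
- Activation with PivCl/Et3N and reaction with lithiated (R)-4-benzyl-1,3-oxazolidin-2-one gives (4R)-4-benzyl-3-{2-[2-(benzyloxy)-4-(4,5-dihydroisoxazol-3-yl)-6-methoxyphenoxy]acetyl}-1,3-oxazolidin-2-one F4.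
- Bu2BOTf/Et3N in CH2Cl2, then 3,4-dimethoxybenzaldehyde at −78 → 0 °C with H2O2 work-up, is an Evans syn glycolate aldol through the Z(O)-boron enolate and a Zimmerman–Traxler chair. It forms the same C7–C8 bond and gives (4R)-4-benzyl-3-{(2R,3S)-2-[2-(benzyloxy)-4-(4,5-dihydroisoxazol-3-yl)-6-methoxyphenoxy]-3-(3,4-dimethoxyphenyl)-3-hydroxypropanoyl}-1,3-oxazolidin-2-one F5.
- LiBH4 in THF/MeOH releases the auxiliary and gives (1S,2S)-2-[2-(benzyloxy)-4-(4,5-dihydroisoxazol-3-yl)-6-methoxyphenoxy]-1-(3,4-dimethoxyphenyl)propane-1,3-diol F6.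
- The conditions of step 7 then cleave the N–O bond and the benzyl ether together and deliver 14.

Step 7.
- What may go wrong: over-reduction of the intermediate imine to an amine or of the liberated aryl ketone, hydrogenolysis of the electron-rich benzylic C7–O bond, or loss of water from the β-hydroxy ketone.
- The fallback replaces hydrogenation by a non-hydrogenative N–O cleavage on a substrate whose benzylic alcohol is tied up. It sets out from 13 and comes back at 14.
- 2,2-Dimethoxypropane/PPTS in acetone gives 5-(4,5-dihydroisoxazol-3-yl)-2-{[(4S,5S)-4-(3,4-dimethoxyphenyl)-2,2-dimethyl-1,3-dioxan-5-yl]oxy}-3-methoxyphenol F7.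
- Mo(CO)6 in MeCN/H2O at 80 °C cleaves the N–O bond and gives 1-(4-{[(4S,5S)-4-(3,4-dimethoxyphenyl)-2,2-dimethyl-1,3-dioxan-5-yl]oxy}-3-hydroxy-5-methoxyphenyl)-3-hydroxypropan-1-one F8.
- Aqueous acetic acid at rt removes the acetonide and gives 14.

Step 1.
- What may go wrong: poor discrimination between the two phenolic oxygens, double alkylation, or lactonisation of the product ester onto the free ortho phenol.
- The fallback reverses the order of the two O-functionalisations. It sets out from 1 and comes back at 5.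
- The dianion of 1 (NaH, 2.1 equiv, DMF, 0 °C) is acylated with one equivalent of 4 at the more nucleophilic O3'. Any O-to-O acyl shift also favours this isomer, because the more acidic 4-OH stays as the phenoxide. This gives 5-formyl-2-hydroxy-3-methoxyphenyl 3,4-dimethoxybenzoate F9.
- Alkylation of the one remaining phenol with 2 (K2CO3, DMF) gives 5.

**Further compounds**
F1 | step 5 | methyl 2-[4-(4,5-dihydroisoxazol-3-yl)-2-hydroxy-6-methoxyphenoxy]acetate | COC(=O)COc1c(O)cc(C2=NOCC2)cc1OC
F2 | step 5 | methyl 2-[2-(benzyloxy)-4-(4,5-dihydroisoxazol-3-yl)-6-methoxyphenoxy]acetate | COC(=O)COc1c(OCc2ccccc2)cc(C2=NOCC2)cc1OC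
F3 | step 5 | 2-[2-(benzyloxy)-4-(4,5-dihydroisoxazol-3-yl)-6-methoxyphenoxy]acetic acid | OC(=O)COc1c(OCc2ccccc2)cc(C2=NOCC2)cc1OC
F4 | step 5 | (4R)-4-benzyl-3-{2-[2-(benzyloxy)-4-(4,5-dihydroisoxazol-3-yl)-6-methoxyphenoxy]acetyl}-1,3-oxazolidin-2-one | O=C(COc1c(OCc2ccccc2)cc(C2=NOCC2)cc1OC)N1[C@H](Cc2ccccc2)COC1=O
F5 | step 5 | (4R)-4-benzyl-3-{(2R,3S)-2-[2-(benzyloxy)-4-(4,5-dihydroisoxazol-3-yl)-6-methoxyphenoxy]-3-(3,4-dimethoxyphenyl)-3-hydroxypropanoyl}-1,3-oxazolidin-2-one | COc1ccc([C@H](O)[C@H](C(=O)N2[C@H](Cc3ccccc3)COC2=O)Oc2c(OCc3ccccc3)cc(C3=NOCC3)cc2OC)cc1OC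
F6 | step 5 | (1S,2S)-2-[2-(benzyloxy)-4-(4,5-dihydroisoxazol-3-yl)-6-methoxyphenoxy]-1-(3,4-dimethoxyphenyl)propane-1,3-diol | COc1ccc([C@H](O)[C@H](CO)Oc2c(OCc3ccccc3)cc(C3=NOCC3)cc2OC)cc1OC
F7 | step 7 | 5-(4,5-dihydroisoxazol-3-yl)-2-{[(4S,5S)-4-(3,4-dimethoxyphenyl)-2,2-dimethyl-1,3-dioxan-5-yl]oxy}-3-methoxyphenol | COc1ccc([C@@H]2OC(C)(C)OC[C@@H]2Oc2c(O)cc(C3=NOCC3)cc2OC)cc1OC
F8 | step 7 | 1-(4-{[(4S,5S)-4-(3,4-dimethoxyphenyl)-2,2-dimethyl-1,3-dioxan-5-yl]oxy}-3-hydroxy-5-methoxyphenyl)-3-hydroxypropan-1-one | COc1ccc([C@@H]2OC(C)(C)OC[C@@H]2Oc2c(O)cc(C(=O)CCO)cc2OC)cc1OC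
F9 | step 1 | 5-formyl-2-hydroxy-3-methoxyphenyl 3,4-dimethoxybenzoate | COc1cc(C=O)cc(OC(=O)c2ccc(OC)c(OC)c2)c1O
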